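The numbers of this flask are made up; what happens was integrated by code.

We have 0.19 M of starting material and the same of reagent in each flask, with 0.380 mM of catalyst against 1.5 mM of added ligand, and the flasks differ in what is fed and how warm they are.

common to all: free catalyst 0.2 mol%; added ligand 1.5 mM; time 4.0 min

| flask | starting material | reagent | temperature | remark |
|---|---|---|---|---|
| dusk | 0.19 M | 1.00 equiv (fed, over 40 s) | 60 °C | all else is in the flask from the start; the feed brings no volume worth counting |
| dawn | 0.19 M (fed, over 2.5 min) | 1.00 equiv | 60 °C | all else is in the flask from the start; the feed brings no volume worth counting |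
| midnight | 0.19 M | 1.00 equiv |  | everything together at the start at 30 °C, warmed to 60 °C at 2.5 min |
| summer | 0.19 M | 1.00 equiv (fed, over 2.5 min) | 60 °C | all else is in the flask from the start; the feed brings no volume worth counting |
| spring | 0.19 M | 1.00 equiv (fed, over 2.5 min) |  | the addition at 30 °C, then warmed to 60 °C; the feed brings no volume worth counting |

    catalyst intermediate A ⇌ catalyst intermediate B (K1 = 0.608, k1 = 17.3 s⁻¹, Ea1 = 82.0 kJ mol⁻¹, ΔH1 = −32.0 kJ mol⁻¹)
    starting material + free catalyst → catalyst intermediate A (k2 = 91.5 M⁻¹ s⁻¹, Ea2 = 40.0 kJ mol⁻¹)
    reagent + catalyst intermediate B ⇌ catalyst intermediate C (K3 = 0.920 M⁻¹, k3 = 179 M⁻¹ s⁻¹, Ea3 = 35.0 kJ mol⁻¹, ΔH3 = −22.0 kJ mol⁻¹)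
    free catalyst + added ligand ⇌ idle complex, settled at all times (K4 = 3950 M⁻¹, ΔH4 = −19.0 kJ mol⁻¹)
    catalyst intermediate C → free catalyst + product (k5 = 18.8 s⁻¹, Ea5 = 67.0 kJ mol⁻¹)
    (constants at 60 °C)

- all constants are for 60 °C and move with temperature by the activation energies and enthalpies

- which flask leads in amount of product, in percent of the starting material charged ("all alike" within 1.5 percentage points) (dusk / dawn / midnight / summer / spring / all alike)
- how much product is there at the end, in percent of the starting material charged: dusk
- how much product is there at the end, in percent of the starting material charged: dawn
- how much product is there at the end, in percent of the starting material charged: midnight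
- how much product is there at the end, in percent of the starting material charged: summer
- how much product is there at the end, in percent of the starting material charged: spring

For whoever takes over the bench: the catalyst holdup is small, so we treat the round as steady. We keep the ligand step at balance, which multiplies the free catalyst's stay by f = 6.92, because idle complex, an off-cycle form, stands beside each free catalyst. Adding the stays of every catalyst form gives our working quantity, the round time τ, the seconds one catalyst needs per turnover, equal to Ct divided by the rate. With starting material and reagent both at c, τ = a + b/c, where a = 0.111 s and b = 0.243 M·s. At the full charge, τ is 1.39 s.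

Integrating gives Ct·t = a(Q−c) + b ln(Q/c), with Q the charge. We dock half the feed from the clock, which is a guess. Our reckoning at 60 °C then gives about 27.3% product in dusk and 21.2% in summer. So expect mostly unreacted charge when you come. Do not lengthen the dusk feed, since the slow feed docks 75.0 s against 20.0 s. Do not add ligand either: its term is already a third of b. We did not reckon the cold flasks by hand.

The forecast names dusk, with dusk 27.9%, dawn 24.9%, midnight 16.1%, summer 22.6% and spring 14.8%. Its dusk and summer figures stand above ours. Its ground: “Rate depends on both concentrations, so the flask with substrates high soonest wins.”

The simulation puts dusk ahead: dusk 28.0%, dawn 24.9%, midnight 16.1%, summer 22.6%, spring 14.9%. Dusk's lead over dawn is 3.1 percentage points. At dusk's end, τ gives a rate of 0.201 mM s⁻¹, and the free catalyst in the run gives 0.204 mM s⁻¹ through the entry step. In the neighbour, dusk with 0.76 M of starting material and 1.52 mM of catalyst, the same reckoning gives 67.2% product, and the run gives 70.3%.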